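**Retrosynthetic overview**
1. Feature: in ring A (C1–C5, C10) the heteroatom-bearing C3 lies para to the methyl-bearing quaternary C10 and ortho to C4. Ring A is therefore a masked 2,4-dimethylphenol whose para carbon lacks only the bond to C9.
2. Key disconnection C9–C10: the bicyclic 1,4-dien-3-one with an exocyclic methylene on C8 comes from a phenol that carries a 2-substituted allyl methyl carbonate on C5, by asymmetric palladium-catalysed dearomative allylation.
3. Ring A is finished first: C1=C2 reduction, reductive methylation (C4 gem-dimethyl, trans C5–H), then a C2=C3 vinyl bromide and hydrogen-atom-transfer hydrogenation for the equatorial C3–Br. The C8 methylene is cleaved to the ketone in between.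
4. Ring B and chain: a C6=C7 enone steers prenylation to C9 (axial, anti to C10–CH3) and methyl addition gives the C8 carbinol. C13 comes from Sharpless epoxidation of the (E)-C12=C13 allylic alcohol, hydride opening, oxidation and methylenation.
5. Ring order: ring A is bought as an arene (2-bromo-1,3-dimethylbenzene) and ring B is the only ring formed. The cyclisation substrate is built from a benzylic bromide and dilithiated methallyl alcohol.

Key step: step 9

Numbering: labdane numbering is used for all bicyclic compounds (ring A C1–C5, C10; ring B C5–C10; chain C11–C16; C17 on C8; C18 and C19 on C4; C20 on C10).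
Assumption: the sense of induction in step 9 cannot be predicted safely for this substrate; the ligand enantiomer that favours the required face of C10 is fixed in a first screen and the route is written for it.

**Step 1**
Reactants: 1 2-bromo-1,3-dimethylbenzene
Product: 2 1-(3-bromo-2,4-dimethylphenyl)ethan-1-one
Conditions: AcCl, AlCl3, CH2Cl2, 0 °C to rt
Reagents that add atoms: acetyl chloride CC(=O)Cl
Why: Friedel–Crafts acylation, in which both methyl groups direct to the same ring position (ortho to one, para to the other, meta to bromine), so a single ketone should form.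

**Step 2**
Reactants: 2 1-(3-bromo-2,4-dimethylphenyl)ethan-1-one
Product: 4 3-bromo-2,4-dimethylphenol, via aryl acetate 3 (not isolated)
Conditions: mCPBA, CF3CO2H, CH2Cl2, rt; solvent changed to MeOH, K2CO3 (cat.), rt
Reagents that add atoms: mCPBA OOC(=O)c1cccc(Cl)c1
Why: Baeyer–Villiger oxidation with migration of the ortho-substituted aryl group gives the aryl acetate, which base-catalysed transesterification with methanol turns into the phenol.

**Step 3**
Reactants: 4 3-bromo-2,4-dimethylphenol
Product: 5 (3-bromo-2,4-dimethylphenoxy)tri(propan-2-yl)silane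
Conditions: i-Pr3SiCl, imidazole, DMF, rt
Reagents that add atoms: chlorotri(propan-2-yl)silane CC(C)[Si](Cl)(C(C)C)C(C)C
Why: Standard silyl ether formation, the bulky silyl group being chosen because it resists the organolithium and alkoxide reagents of steps 4 and 6.

**Step 4**
Reactants: 5 (3-bromo-2,4-dimethylphenoxy)tri(propan-2-yl)silane
Product: 7 [2,6-dimethyl-3-(triisopropylsilyloxy)phenyl]methanol, via aryllithium 6 (not isolated)
Conditions: n-BuLi, THF, −78 °C; then dry paraformaldehyde, −78 °C to rt; H2O
Reagents that add atoms: paraformaldehyde (reacts as formaldehyde) C=O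
Why: Bromine–lithium exchange followed by 1,2-addition of the aryllithium to formaldehyde installs C6 between the two methyl groups.

**Step 5**
Reactants: 7 [2,6-dimethyl-3-(triisopropylsilyloxy)phenyl]methanol
Product: 8 [3-(bromomethyl)-2,4-dimethylphenoxy]tri(propan-2-yl)silane
Conditions: CBr4, PPh3, CH2Cl2, 0 °C
Reagents that add atoms: tetrabromomethane BrC(Br)(Br)Br
Why: The Appel reaction converts the benzylic alcohol to the bromide under neutral conditions that leave the aryl silyl ether intact.

**Step 6**
Reactants: 8 [3-(bromomethyl)-2,4-dimethylphenoxy]tri(propan-2-yl)silane; 9 2-methylprop-2-en-1-ol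
Product: 11 2-methylidene-4-[2,6-dimethyl-3-(triisopropylsilyloxy)phenyl]butan-1-ol, via dilithio dianion 10 (not isolated)
Conditions: 9 (2 equiv), n-BuLi (4 equiv), TMEDA, Et2O–hexane, 0 °C to rt; then 8, THF, −78 to 0 °C; H2O
Reagents that add atoms: none
Why: SN2 alkylation of the O,C-dilithiated methallyl alcohol at its carbon terminus by the reactive benzylic bromide joins C6 to C7 and gives the 2-substituted allyl alcohol directly.

**Step 7**
Reactants: 11 2-methylidene-4-[2,6-dimethyl-3-(triisopropylsilyloxy)phenyl]butan-1-ol
Product: 12 methyl 2-methylidene-4-[2,6-dimethyl-3-(triisopropylsilyloxy)phenyl]butyl carbonate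
Conditions: ClCO2Me, pyridine, CH2Cl2, 0 °C
Reagents that add atoms: methyl chloroformate COC(=O)Cl
Why: O-acylation of the primary allylic alcohol with a chloroformate gives the carbonate leaving group, which later releases its own base.

**Step 8**
Reactants: 12 methyl 2-methylidene-4-[2,6-dimethyl-3-(triisopropylsilyloxy)phenyl]butyl carbonate
Product: 13 3-[3-(methoxycarbonyloxymethyl)but-3-enyl]-2,4-dimethylphenol
Conditions: Bu4NF, AcOH, THF, 0 °C
Reagents that add atoms: none
Why: Fluoride-induced desilylation of the aryl silyl ether, buffered with acetic acid so that the phenolate is protonated at once and cannot attack the carbonate.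

**Step 9**
Reactants: 13 3-[3-(methoxycarbonyloxymethyl)but-3-enyl]-2,4-dimethylphenol
Product: 14 (4aR)-1,4a-dimethyl-6-methylidene-5,6,7,8-tetrahydronaphthalen-2(4aH)-one (ring A 1,4-dien-3-one, methyls on C4 and C10, C8 exocyclic methylene, C10 R)
Conditions: Pd2(dba)3·CHCl3 (2.5 mol %), trans-N,N′-bis(2-diphenylphosphinobenzoyl)cyclohexane-1,2-diamine (7.5 mol %, enantiomer chosen for the configuration of 14), degassed 1,4-dioxane (0.01 M), rt
Reagents that add atoms: none
Why: Zerovalent palladium ionises the allyl carbonate of 13 to a cationic 2-substituted allylpalladium unit (divalent palladium), CO2 is lost, and the methoxide left behind deprotonates the phenol, so the nucleophile is made without external base. The phenolate then attacks the CH2 terminus C9 through its para carbon C10, on the allyl face away from the metal, which forms C9–C10, dearomatises ring A to the cross-conjugated dienone and returns zerovalent palladium. The closest known reactions are the palladium-catalysed intramolecular asymmetric allylic dearomatisation of phenols (spirodienones from para-tethered allyl carbonates) and the base-induced Ar2-6 para-alkylation of phenolates. Ring B (C5–C10) closes as a six-membered carbocycle in the Ar2-6 mode: the ring carbon next to the tether attacks, the departing palladium is exocyclic, and the central allyl carbon C8 stays in the ring with the methylene on it. The one new stereocentre, quaternary C10, is controlled by the chiral pocket of the diphosphine ligand, which selects the face of the flat phenolate that meets the allyl terminus, and because both termini are identical CH2 groups no allyl regio- or geometric isomers can arise. The step needs para C-alkylation to win over attack at C4 and over O-alkylation: C10 bears the larger phenolate coefficient, is flanked by the unsubstituted C1–H whereas C4 is wedged between C3–O and C5, and leads to the more stable cross-conjugated dienone, while intramolecular O-alkylation would need a strained eight-membered meta-bridged ether and intermolecular O-allylation is held back by dilution and is reversible under the catalyst.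

**Step 10**
Reactants: 14 dienone
Product: 15 (4aS)-1,4a-dimethyl-6-methylidene-4,4a,5,6,7,8-hexahydronaphthalen-2(3H)-one (4-en-3-one, C8 methylene kept)
Conditions: Cu(OAc)2·H2O (5 mol %), 1,2-bis(diphenylphosphino)benzene (5 mol %), (EtO)2MeSiH, t-BuOH, toluene, rt
Reagents that add atoms: none
Why: Copper hydride catalysed conjugate reduction attacks only the disubstituted C1=C2 arm, because the C4=C5 arm is tetrasubstituted and the isolated C8 methylene is no Michael acceptor.

**Step 11**
Reactants: 15 4-en-3-one
Product: 17 (5S,10S)-4,4,10-trimethyl-8-methylidene-trans-decalin-3-one (C5–H anti to C10–CH3), via lithium enolate 16 (not isolated)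
Conditions: Li (2.2 equiv), t-BuOH (1.0 equiv), NH3(l)–THF, −78 to −33 °C; then MeI, −78 to −33 °C
Reagents that add atoms: iodomethane CI
Why: In this dissolving-metal reductive alkylation C5 is protonated axially to give the trans ring fusion, and the regiodefined C3–C4 enolate is C-methylated to the gem-dimethyl group while the isolated alkene is inert.

**Step 12**
Reactants: 17 trans-decalin-3-one
Product: 18 2,4,6-triisopropylbenzenesulfonylhydrazone of 17
Conditions: 2,4,6-(i-Pr)3C6H2SO2NHNH2, HCl (cat.), THF–MeOH, rt
Reagents that add atoms: 2,4,6-triisopropylbenzenesulfonohydrazide NNS(=O)(=O)c1c(C(C)C)cc(C(C)C)cc1C(C)C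
Why: Acid-catalysed hydrazone condensation at the only carbonyl group, kept at room temperature so that the hydrazide does not break down to diimide.

**Step 13**
Reactants: 18 sulfonylhydrazone
Product: 20 (5S,10S)-3-bromo-4,4,10-trimethyl-8-methylidene-trans-decal-2-ene, via vinyllithium 19 (not isolated)
Conditions: n-BuLi (2.2 equiv), TMEDA, THF–hexane, −78 to 0 °C; then BrCH2CH2Br, −78 °C to rt
Reagents that add atoms: 1,2-dibromoethane BrCCBr
Why: In the Shapiro reaction, deprotonation at N–H and at C2 (the only α-CH2) and loss of sulfinate and N2 give the C3 vinyllithium, which 1,2-dibromoethane brominates without any reagent that could add to the C8 methylene.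

**Step 14**
Reactants: 20 vinyl bromide with C8 methylene
Product: 21 (5S,10S)-3-bromo-4,4,10-trimethyl-trans-decal-2-en-8-one
Conditions: OsO4 (2 mol %), NaIO4, 2,6-lutidine, dioxane–H2O, rt
Reagents that add atoms: osmium tetroxide O=[Os](=O)(=O)=O; sodium periodate [Na+].[O-]I(=O)(=O)=O
Why: In the Lemieux–Johnson oxidation OsO4 dihydroxylates the electron-rich, unhindered 1,1-disubstituted alkene much faster than the electron-poor neopentyl vinyl bromide, and periodate cleaves the diol to the C8 ketone.

**Step 15**
Reactants: 21 vinyl bromide ketone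
Product: 22 (3R,5S,10S)-3-bromo-4,4,10-trimethyl-trans-decalin-8-one (Br equatorial, cis to C10–CH3)
Conditions: Mn(dpm)3 (10 mol %), PhSiH3, t-BuOOH, i-PrOH, rt, Ar
Reagents that add atoms: none
Why: Metal-hydride hydrogen atom transfer hydrogenation, a method known to reduce alkenyl halides without hydrogenolysis, adds H· to C2, and the bromine-stabilised C3 radical takes its second hydrogen axially on the face away from the axial C4 and C10 methyls, which leaves bromine equatorial.

**Step 16**
Reactants: 22 bromo ketone
Product: 24 (3R,5S,10S)-3-bromo-4,4,10-trimethyl-trans-decal-6-en-8-one, via lithium enolate 23 (not isolated)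
Conditions: LiN(i-Pr)2, THF, −78 °C; then PhS(Cl)=N-t-Bu, −78 °C
Reagents that add atoms: none
Why: In the Mukaiyama dehydrogenation, kinetic deprotonation at the unhindered C7, sulfur transfer and syn-elimination give the enone, and C6=C7 is the only possible position because C10 bears no hydrogen.

**Step 17**
Reactants: 24 C6=C7 enone; 25 1-bromo-3-methylbut-2-ene (prenyl bromide)
Product: 27 (3R,5S,9R,10R)-3-bromo-4,4,10-trimethyl-9-(3-methylbut-2-enyl)-trans-decal-6-en-8-one (prenyl axial, trans to C10–CH3), via lithium dienolate 26 (not isolated)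
Conditions: LiN(i-Pr)2, THF, −78 °C; DMPU, 25, −78 to −40 °C
Reagents that add atoms: none
Why: Kinetic α′-deprotonation of the enone (C7 is sp2, so C9 is the only α-CH2, as in the α′-alkylation of isophorone) and SN2 alkylation of the cross-conjugated dienolate proceed with axial entry of the allylic bromide on the face opposite the adjacent axial C10–CH3, which sets C9.

**Step 18**
Reactants: 27 9-prenyl enone
Product: 28 (3R,5S,9R,10R)-3-bromo-4,4,10-trimethyl-9-(3-methylbut-2-enyl)-trans-decalin-8-one
Conditions: Cu(OAc)2·H2O (5 mol %), 1,2-bis(diphenylphosphino)benzene (5 mol %), (EtO)2MeSiH, t-BuOH, toluene, rt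
Reagents that add atoms: none
Why: Copper hydride catalysed conjugate reduction is specific for the enone, spares the trisubstituted chain alkene and the alkyl bromide, and runs through the C7–C8 enolate, so C9 is not epimerised.

**Step 19**
Reactants: 28 9-prenyl ketone
Product: 29 (3R,5S,8R,9R,10R)-3-bromo-4,4,8,10-tetramethyl-9-(3-methylbut-2-enyl)-trans-decalin-8-ol (OH axial, cis to C10–CH3, trans-diaxial to the chain)
Conditions: MeLi, anhydrous CeCl3, THF, −78 °C; then 28, −78 °C; H2O
Reagents that add atoms: methyllithium [Li]C
Why: In this organocerium 1,2-addition, whose low basicity suppresses enolisation, the axial trajectory at C8 is closed by the syn-axial C10–CH3, so methyl should enter equatorially and leave the hydroxyl axial.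

**Step 20**
Reactants: 29 tertiary alcohol
Product: 30 (E)-allylic alcohol, 14-hydroxy derivative of 29 with chain CH2–CH=C(CH3)–CH2OH
Conditions: SeO2 (0.3 equiv), t-BuOOH, salicylic acid (cat.), CH2Cl2, 0 °C to rt
Reagents that add atoms: tert-butyl hydroperoxide CC(C)(C)OO; selenium dioxide O=[Se]=O
Why: SeO2 allylic oxidation (ene reaction, then [2,3]-sigmatropic shift) of a prenyl group is selective for the methyl group trans to the chain and gives the (E)-allylic alcohol.

**Step 21**
Reactants: 30 (E)-allylic alcohol
Product: 31 (12S,13S)-12,13-epoxy-14-ol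
Conditions: Ti(Oi-Pr)4 (20 mol %), L-(+)-diethyl tartrate (24 mol %), t-BuOOH, 4 Å molecular sieves, CH2Cl2, −20 °C
Reagents that add atoms: tert-butyl hydroperoxide CC(C)(C)OO
Why: Sharpless asymmetric epoxidation is reagent-controlled, and L-(+)-tartrate, which turns (E)-allylic alcohols such as geraniol into their (2S,3S)-epoxides, delivers oxygen to the same face here, sets the C13–O bond, and converts any decalin antipode left from step 9 into a separable diastereomer.

**Step 22**
Reactants: 31 epoxy alcohol
Product: 32 (13R)-8,13,14-triol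
Conditions: LiAlH4, THF, 0 °C; aqueous work-up
Reagents that add atoms: none
Why: SN2 hydride opening of the 2-methyl-2,3-epoxy alcohol at the less substituted C12 leaves the C13–O bond and its configuration untouched, while the equatorial neopentyl bromide is too hindered to be displaced at 0 °C.

**Step 23**
Reactants: 32 triol
Product: 33 (13R)-8,13-dihydroxy-14-al
Conditions: SO3·pyridine, DMSO, Et3N, CH2Cl2, 0 °C
Reagents that add atoms: none
Why: Parikh–Doering oxidation affects only the primary C14 alcohol, since both other hydroxyls are tertiary, and avoids glycol cleavage.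

**Step 24**
Reactants: 33 hydroxy aldehyde
Product: 34 target, (3R,5S,8R,9R,10R,13R)-3-bromo-8,13-dihydroxy bicyclic diterpene with the C14=C15 vinyl group
Conditions: Ph3PCH3Br, KOt-Bu (excess), THF, 0 °C; then 33, 0 °C to rt
Reagents that add atoms: methyltriphenylphosphonium bromide C[P+](c1ccccc1)(c1ccccc1)c1ccccc1.[Br-]
Why: Wittig methylenation with excess ylide (the free hydroxyls are merely deprotonated) converts the non-epimerisable α-hydroxy aldehyde into the vinyl group and completes the target.

**Compound list**
1 | 2-bromo-1,3-dimethylbenzene | Cc1cccc(C)c1Br | starting material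
2 | 1-(3-bromo-2,4-dimethylphenyl)ethan-1-one | CC(=O)c1ccc(C)c(Br)c1C | intermediate
3 | 3-bromo-2,4-dimethylphenyl acetate | CC(=O)Oc1ccc(C)c(Br)c1C | intermediate
4 | 3-bromo-2,4-dimethylphenol | Cc1ccc(O)c(C)c1Br | intermediate
5 | (3-bromo-2,4-dimethylphenoxy)tri(propan-2-yl)silane | Cc1ccc(O[Si](C(C)C)(C(C)C)C(C)C)c(C)c1Br | intermediate
6 | [2,6-dimethyl-3-(triisopropylsilyloxy)phenyl]lithium | Cc1ccc(O[Si](C(C)C)(C(C)C)C(C)C)c(C)c1[Li] | intermediate
7 | [2,6-dimethyl-3-(triisopropylsilyloxy)phenyl]methanol | Cc1ccc(O[Si](C(C)C)(C(C)C)C(C)C)c(C)c1CO | intermediate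
8 | [3-(bromomethyl)-2,4-dimethylphenoxy]tri(propan-2-yl)silane | Cc1ccc(O[Si](C(C)C)(C(C)C)C(C)C)c(C)c1CBr | intermediate
9 | 2-methylprop-2-en-1-ol | CC(=C)CO | starting material
10 | O,C-dilithiated 2-methylprop-2-en-1-ol | [Li]CC(=C)CO[Li] | intermediate
11 | 2-methylidene-4-[2,6-dimethyl-3-(triisopropylsilyloxy)phenyl]butan-1-ol | Cc1ccc(O[Si](C(C)C)(C(C)C)C(C)C)c(C)c1CCC(=C)CO | intermediate
12 | methyl carbonate of 11 | Cc1ccc(O[Si](C(C)C)(C(C)C)C(C)C)c(C)c1CCC(=C)COC(=O)OC | intermediate
13 | 3-[3-(methoxycarbonyloxymethyl)but-3-enyl]-2,4-dimethylphenol | Cc1ccc(O)c(C)c1CCC(=C)COC(=O)OC | intermediate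
14 | (4aR)-1,4a-dimethyl-6-methylidene-5,6,7,8-tetrahydronaphthalen-2(4aH)-one | C=C1C[C@]2(C)C=CC(=O)C(C)=C2CC1 | intermediate
15 | (4aS)-1,4a-dimethyl-6-methylidene-4,4a,5,6,7,8-hexahydronaphthalen-2(3H)-one | C=C1C[C@]2(C)CCC(=O)C(C)=C2CC1 | intermediate
16 | lithium C3–C4 enolate, trans-fused | C=C1C[C@]2(C)CCC(O[Li])=C(C)[C@H]2CC1 | intermediate
17 | (5S,10S)-4,4,10-trimethyl-8-methylidene-trans-decalin-3-one | C=C1C[C@]2(C)CCC(=O)C(C)(C)[C@H]2CC1 | intermediate
18 | 2,4,6-triisopropylbenzenesulfonylhydrazone of 17 | C=C1C[C@]2(C)CC/C(=N\NS(=O)(=O)c3c(C(C)C)cc(C(C)C)cc3C(C)C)C(C)(C)[C@H]2CC1 | intermediate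
19 | C3 vinyllithium | C=C1C[C@]2(C)CC=C([Li])C(C)(C)[C@H]2CC1 | intermediate
20 | (5S,10S)-3-bromo-4,4,10-trimethyl-8-methylidene-trans-decal-2-ene | C=C1C[C@]2(C)CC=C(Br)C(C)(C)[C@H]2CC1 | intermediate
21 | (5S,10S)-3-bromo-4,4,10-trimethyl-trans-decal-2-en-8-one | O=C1C[C@]2(C)CC=C(Br)C(C)(C)[C@H]2CC1 | intermediate
22 | (3R,5S,10S)-3-bromo-4,4,10-trimethyl-trans-decalin-8-one | O=C1C[C@]2(C)CC[C@@H](Br)C(C)(C)[C@H]2CC1 | intermediate
23 | lithium C7–C8 enolate of 22 | [Li]OC=1C[C@]2(C)CC[C@@H](Br)C(C)(C)[C@H]2CC=1 | intermediate
24 | (3R,5S,10S)-3-bromo-4,4,10-trimethyl-trans-decal-6-en-8-one | O=C1C[C@]2(C)CC[C@@H](Br)C(C)(C)[C@H]2C=C1 | intermediate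
25 | 1-bromo-3-methylbut-2-ene | CC(C)=CCBr | starting material
26 | lithium cross-conjugated dienolate of 24 | [Li]OC1=C[C@]2(C)CC[C@@H](Br)C(C)(C)[C@H]2C=C1 | intermediate
27 | 9-prenyl enone (3R,5S,9R,10R) | CC(C)=CC[C@@H]1[C@]2(C)CC[C@@H](Br)C(C)(C)[C@H]2C=CC1=O | intermediate
28 | 9-prenyl ketone (3R,5S,9R,10R) | CC(C)=CC[C@@H]1[C@]2(C)CC[C@@H](Br)C(C)(C)[C@H]2CCC1=O | intermediate
29 | 8-methyl carbinol (3R,5S,8R,9R,10R) | CC(C)=CC[C@@H]1[C@]2(C)CC[C@@H](Br)C(C)(C)[C@H]2CC[C@@]1(C)O | intermediate
30 | (E)-12-ene-8,14-diol | OC/C(C)=C/C[C@@H]1[C@]2(C)CC[C@@H](Br)C(C)(C)[C@H]2CC[C@@]1(C)O | intermediate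
31 | (12S,13S)-12,13-epoxy-8,14-diol | OC[C@]3(C)O[C@H]3C[C@@H]1[C@]2(C)CC[C@@H](Br)C(C)(C)[C@H]2CC[C@@]1(C)O | intermediate
32 | (13R)-8,13,14-triol | OC[C@](C)(O)CC[C@@H]1[C@]2(C)CC[C@@H](Br)C(C)(C)[C@H]2CC[C@@]1(C)O | intermediate
33 | (13R)-8,13-dihydroxy-14-al | O=C[C@](C)(O)CC[C@@H]1[C@]2(C)CC[C@@H](Br)C(C)(C)[C@H]2CC[C@@]1(C)O | intermediate
34 | (1R,2R,4aS,6R,8aR)-6-bromo-1-[(3R)-3-hydroxy-3-methylpent-4-enyl]-2,5,5,8a-tetramethyldecahydronaphthalen-2-ol | C=C[C@](C)(O)CC[C@@H]1[C@]2(C)CC[C@@H](Br)C(C)(C)[C@H]2CC[C@@]1(C)O | target

**Step count**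
Total step count: 24. Longest linear sequence: 24 steps, from 1 to 34. Compounds 9 and 25 are bought.

**Steps most likely to fail**

1. Step 9. C-alkylation through the ortho carbon C4 may compete with para attack, and the catalyst may discriminate poorly between the two faces of C10.
   - The fallback uses no palladium and no chiral catalyst, and secures configuration by resolution. It sets out from 11.
   - The alcohol is exchanged for chloride (MsCl, Et3N, then LiCl, THF) to give the allylic chloride F1, and Bu4NF/AcOH frees the phenolic chloride F2.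
   - The potassium phenolate (KOt-Bu, t-BuOH, high dilution, reflux) is cyclised in the classical Ar2-6 manner to the racemic dienone F3. The protic solvent solvates oxygen and steers alkylation to the para carbon.
   - Preparative chromatography on a chiral stationary phase brings the route back at 14.

2. Step 19. The equatorial approach passes close to the axial C11, so addition may become slow enough for enolisation to take over, or facial selectivity at C8 may erode.
   - The fallback uses a reversible nucleophile under product-stability control and sets out from 28.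
   - Dimethylsulfoxonium methylide (Me3S(O)I, NaH, DMSO–THF, rt) adds reversibly and closes the ring from the more stable equatorial betaine to give the spiro-epoxide F4 (CH2 equatorial, O axial).
   - LiBHEt3 (THF, 0 °C) opens F4 at the CH2 terminus, and the route is rejoined at 29.

3. Step 15. Hydrogen atom transfer to the hindered, electron-poor C2=C3 may be sluggish, and bromine may be lost by β-scission after hydrogen delivery to the wrong carbon.
   - The fallback is ionic, sets out from 17, and bypasses 18 to 21.
   - LiBH(s-Bu)3 (THF, −78 °C) reduces the C3 ketone from the equatorial side to the axial alcohol F5.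
   - Appel bromination with inversion (PPh3, CBr4, toluene, heat) gives the equatorial bromide F6. Elimination and methyl shift are the competing processes to watch.
   - Lemieux–Johnson cleavage of the C8 methylene (OsO4, NaIO4, 2,6-lutidine) returns to the route at 22.

**Further compounds**
F1 | step 9 | [3-(3-(chloromethyl)but-3-enyl)-2,4-dimethylphenoxy]tri(propan-2-yl)silane | Cc1ccc(O[Si](C(C)C)(C(C)C)C(C)C)c(C)c1CCC(=C)CCl
F2 | step 9 | 3-[3-(chloromethyl)but-3-enyl]-2,4-dimethylphenol | Cc1ccc(O)c(C)c1CCC(=C)CCl
F3 | step 9 | racemic 1,4a-dimethyl-6-methylidene-5,6,7,8-tetrahydronaphthalen-2(4aH)-one | C=C1CC2(C)C=CC(=O)C(C)=C2CC1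
F4 | step 19 | 8,17-spiro-epoxide of the 9-prenyl decalin (O axial, CH2 equatorial) | CC(C)=CC[C@@H]1[C@]2(C)CC[C@@H](Br)C(C)(C)[C@H]2CC[C@]13CO3
F5 | step 15 | 4,4,10-trimethyl-8-methylidene-trans-decalin-3-ol, OH axial (trans to C10–CH3) | C=C1C[C@]2(C)CC[C@H](O)C(C)(C)[C@H]2CC1
F6 | step 15 | (3R,5S,10S)-3-bromo-4,4,10-trimethyl-8-methylidene-trans-decalin, Br equatorial | C=C1C[C@]2(C)CC[C@@H](Br)C(C)(C)[C@H]2CC1
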